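At 1.00 h on the clock the violet run still holds 41.9% of its E and the blue run 22.3%, and this pair tells me what to leave you. The flask on the bench is E with a trace of G, turning E into J.

| flask | E | G | remark |
|---|---|---|---|
| violet | 0.050 M | 0.0067 mol% | run made earlier |
| blue | 0.050 M | 0.015 mol% | run made earlier |
| red | 0.025 M | 0.01 mol% | run made earlier |
| flask | 0.050 M | 0.01 mol% |  |

| run | time / h | J / % | E / % |
|---|---|---|---|
| violet | 0.417 | 27.8 | 71.2 |
| violet | 1.00 | 56.8 | 41.9 |
| violet | 2.00 | 82.2 | 18.7 |
| violet | 3.00 | 92.1 | 7.8 |
| violet | 4.00 | 97.6 | 4.8 |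
| violet | 6.00 | 99.9 | 0.1 |
| violet | 8.00 | 100.5 | 0.4 |
| blue | 1.00 | 75.9 | 22.3 |
| blue | 2.00 | 94.5 | 6.0 |
| blue | 3.00 | 98.1 | 2.7 |
| blue | 4.00 | 100.0 | 0 |
| blue | 5.00 | 100.8 | 0 |
| blue | 6.00 | 99.7 | 0.5 |
| blue | 8.00 | 98.6 | 0 |
| red | 1.33 | 60.5 | 40.2 |
| red | 3.00 | 90.4 | 12.0 |
| red | 4.00 | 92.9 | 5.2 |
| red | 6.00 | 98.2 | 0.1 |
| red | 8.00 | 100.1 | 0 |

(scatter of a reading: 1 percentage point)



1. factor on the rate of making J when 50% of the E are converted if G is charged twice over
2. factor on the rate when 50% of the E are converted if G is charged at 0.1 mol% instead

Each run loses a roughly steady fraction of its E per hour (pseudo-first-order), so ln(1/fraction left) grows in step with time. If I divide the blue value by the violet one at the same hour, time drops out and the ratio of rates remains. The logarithm of that ratio over the logarithm of the ratio of loadings reads 0.677, within the scatter of two readings, the catalyst order.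

Scaled from violet by this order, the flask reaches 50% conversion of E at about 0.608 h. The violet run, with less G, already reads 99.9% J after 6.00 h, so I expect about the same in the flask by then. Do not dilute the flask: the red run, at this loading on half the E and so with less G per litre, takes 1.01 h to its half-way point, reckoned from its first reading, and the order, applied to G per litre, foretells 0.971 h.

The forecast gives 1.55 for doubling G and 4 for 0.1 mol%, calling that step “an extrapolation well outside the tested range”. With the same E charged, equal conversion means equal E, so the rate goes with the loss per hour, and my order gives 1.60 and a higher 4.75.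

The flask gives 1.58 and 4.14.

    E + G ⇌ D (K = 960 L mol⁻¹, k = 8400 L mol⁻¹ min⁻¹)
    D → G + J (k = 980 min⁻¹)
    2 G ⇌ X, settled at all times (K = 2.20 × 10⁵ L mol⁻¹)

Read back, 1.58 is an order of 0.660 against my 0.677. At 0.631 h in the flask, D, the enzyme holding E, falls back 0.0089 times as fast as it goes on to J, and X, the paired form outside the working round, is 45.1% of the catalyst. The step to 0.1 mol% reads back as an order of 0.617, and at the same conversion in that flask X is 77.3% of the catalyst.

(The earlier runs and the new flask were generated by integration with made-up constants; the scatter is artificial.)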